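The tetrahydrofuran (O1, C2 carrying guaiacyl ring A, C3 carrying C6, C4 carrying the C7 ketone of syringyl ring B, C5) is cut at O1–C5 and C3–C4. Because O1–C5–C4–C7=O is a β-alkoxy ketone and C3 can be the β-carbon of a nitroalkene with C6 as nitro carbon, one base-triggered domino joins an (S)-γ-hydroxy nitroalkene to a ring B aryl vinyl ketone: the C2 hydroxyl adds to the enone and the C4 enolate closes onto C3. This single operation makes the ring, both bonds and the C3 and C4 stereocentres under control of C2. Both partners carry triisopropylsilyl-protected phenols; the carbinol is freed just before use.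

Key step: step 11

Remark on the chemistry: in this ring numbering the target is (2S,3R,4S) with the three substituents alternating faces (all-trans), so the carbinol of the nitroalkene must be S. The phenols are carried as TIPS ethers because a smaller aryl silyl ether para to the ketone would not survive the basic steps. Abbreviations: ArA = 3-methoxy-4-(triisopropylsilyloxy)phenyl, ArB = 3,5-dimethoxy-4-(triisopropylsilyloxy)phenyl.

Step 1
Reactants: 1 vanillin
Product: 2 ArA-carbaldehyde (3-methoxy-4-(triisopropylsilyloxy)benzaldehyde)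
Conditions: TIPSCl, imidazole, DMF, rt
Reagents that add atoms: chlorotriisopropylsilane, CC(C)[Si](Cl)(C(C)C)C(C)C
Why: Imidazole-promoted O-silylation masks the acidic phenol before the Grignard step, and the bulky TIPS group is chosen for its resistance to the basic steps ahead.

Step 2
Reactants: 2 ArA-carbaldehyde
Product: 3 rac-1-ArA-prop-2-en-1-ol
Conditions: CH2=CHMgBr, THF, −78 to 0 °C; aq. NH4Cl
Reagents that add atoms: vinylmagnesium bromide, C=C[Mg]Br
Why: Grignard 1,2-addition to the aldehyde; the new carbinol centre is formed racemic and is resolved in step 3.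

Step 3
Reactants: 3 rac-1-ArA-prop-2-en-1-ol
Product: 4 (S)-1-ArA-prop-2-en-1-ol
Conditions: vinyl acetate, Candida antarctica lipase B on acrylic resin (Novozym 435), MTBE, 30 °C, stopped just past 50% conversion
Reagents that add atoms: none
Why: Lipase-catalysed kinetic resolution by enantioselective transesterification, in which the R-alcohol (aryl large, vinyl medium) should be acetylated and the S-alcohol recovered, its enantiopurity rising as conversion passes one half; this fixes C2 of the target.

Step 4
Reactants: 4 (S)-1-ArA-prop-2-en-1-ol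
Product: 5 (S)-1-ArA-1-(triethylsilyloxy)prop-2-ene
Conditions: TESCl, imidazole, CH2Cl2, 0 °C
Reagents that add atoms: chlorotriethylsilane, CC[Si](Cl)(CC)CC
Why: Silylation of the secondary alcohol without touching the stereocentre; the TES ether should survive ozonolysis and the Henry/elimination sequence and later leave under acid mild enough to spare the aryl TIPS ether.

Step 5
Reactants: 5 (S)-1-ArA-1-(triethylsilyloxy)prop-2-ene
Product: 7 (R)-2-ArA-2-(triethylsilyloxy)acetaldehyde, via secondary ozonide 6 (not isolated)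
Conditions: O3, CH2Cl2, −78 °C (Sudan red end point); then PPh3, −78 °C to rt
Reagents that add atoms: ozone, [O-][O+]=O
Why: Ozonolysis of the terminal alkene, far more reactive than the arene at −78 °C, then neutral PPh3 reduction of the ozonide, which should leave the enolisable α-silyloxy aldehyde configurationally intact (R only because the CIP priorities change); the ozonide carbon is a transient mixed centre.

Step 6
Reactants: 7 (R)-2-ArA-2-(triethylsilyloxy)acetaldehyde; 8 nitromethane
Product: 11 (S,E)-1-ArA-3-nitro-1-(triethylsilyloxy)prop-2-ene, via nitroaldol 9 (not isolated), via nitroaldol mesylate 10 (not isolated)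
Conditions: MeNO2 (solvent), iPr2NEt (20 mol %), 0 °C; evaporate; MsCl, iPr2NEt, CH2Cl2, −40 to 0 °C
Reagents that add atoms: none
Why: Henry (nitroaldol) addition followed by mesylation and E1cB elimination to the conjugated E-nitroalkene; nitromethane is far more acidic than the α-C–H of 7, so the hindered amine should not enolise C2, and the mixed carbinol centre of 9 is erased on elimination.

Step 7
Reactants: 11 (S,E)-1-ArA-3-nitro-1-(triethylsilyloxy)prop-2-ene
Product: 12 (S,E)-1-ArA-3-nitroprop-2-en-1-ol
Conditions: AcOH–THF–H2O (3:1:1), rt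
Reagents that add atoms: none
Why: Acid-catalysed hydrolysis of the secondary TES ether, to which the aryl TIPS ether and the nitroalkene are inert; the electron-poor nitrovinyl group disfavours benzylic ionisation and no base is present to remove the γ-hydrogen, so C2 should stay S.

Step 8
Reactants: 13 syringaldehyde
Product: 14 ArB-carbaldehyde (3,5-dimethoxy-4-(triisopropylsilyloxy)benzaldehyde)
Conditions: TIPSCl, imidazole, DMF, 40 °C
Reagents that add atoms: chlorotriisopropylsilane, CC(C)[Si](Cl)(C(C)C)C(C)C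
Why: O-Silylation of the phenol, warmed because of the two flanking methoxy groups; TIPS is used because this silyl ether will sit para to a ketone and must resist base.

Step 9
Reactants: 14 ArB-carbaldehyde
Product: 15 rac-1-ArB-prop-2-en-1-ol
Conditions: CH2=CHMgBr, THF, −78 to 0 °C; aq. NH4Cl
Reagents that add atoms: vinylmagnesium bromide, C=C[Mg]Br
Why: Grignard 1,2-addition to the aldehyde; the racemic carbinol centre is removed by the oxidation in step 10.

Step 10
Reactants: 15 rac-1-ArB-prop-2-en-1-ol
Product: 16 1-ArB-prop-2-en-1-one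
Conditions: Dess–Martin periodinane, CH2Cl2, 0 °C
Reagents that add atoms: none
Why: Dess–Martin oxidation of the benzylic, allylic carbinol under non-basic conditions gives the polymerisation-prone aryl vinyl ketone, which is used at once.

Step 11
Reactants: 12 (S,E)-1-ArA-3-nitroprop-2-en-1-ol; 16 1-ArB-prop-2-en-1-one (1.5 equiv)
Product: 18 (2S,3R,4S)-2-ArA-3-(nitromethyl)-4-(ArB-carbonyl)oxolane, via oxa-Michael adduct 17 (not isolated)
Conditions: 1-[3,5-bis(trifluoromethyl)phenyl]-3-[2-(dimethylamino)ethyl]thiourea (10 mol %), BHT (1 mol %), toluene, 0 °C to rt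
Reagents that add atoms: none
Why: Proposed new method: the amine site of the catalyst acts as general base so that the C2 hydroxyl of 12 adds to the unhindered CH2 terminus of 16 (O1–C5), and the enolate of 17 so formed attacks C3 of the thiourea-activated nitroalkene (C3–C4) before it can revert, the nitronate then being protonated. The closest known reaction type is the domino oxa-Michael/Michael (3+2) annulation of γ-hydroxy enones with nitroalkenes, and of 2-(2-nitrovinyl)phenols with enones or enals; here the hydroxyl sits on the nitroalkene partner and an aryl vinyl ketone is the external acceptor. The ring closes by a 5-exo-trig conjugate addition of the C4 enolate onto C3, with the C3=C6 bond outside the ring. C3 is set by C2: ring A takes the pseudo-equatorial place in the envelope-like transition state and the enolate reaches the alkene face anti to it, giving 2,3-trans. C4 is enolisable and should settle trans to the C3 nitromethyl group under the amine, so the all-trans isomer is also the thermodynamic one. The step needs the alkoxide to choose the vinyl ketone over the nitroalkene and to add faster than the γ-C–H of 12 is removed; the terminal acceptor carbon of 16 against the β-branched nitroalkene, the excess of 16 present from the start, and a weakly basic hydrogen-bonding catalyst at low temperature are meant to secure this.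

Step 12
Reactants: 18 (2S,3R,4S)-2-ArA-3-(nitromethyl)-4-(ArB-carbonyl)oxolane
Product: 21 (2S,3R,4S)-2-ArA-3-(hydroxymethyl)-4-(ArB-carbonyl)oxolane, via sodium nitronate 19 (not isolated), via keto aldehyde 20 (not isolated)
Conditions: NaOMe (1.05 equiv), MeOH–CH2Cl2, −20 °C; O3, −78 °C; N2 purge; NaBH4, −78 °C; pH 7 buffer
Reagents that add atoms: ozone, [O-][O+]=O
Why: Oxidative Nef reaction with reductive quench: one equivalent of NaOMe deprotonates the nitro group (by far the most acidic site), ozone cleaves the nitronate C=N bond to the aldehyde and nitrite, and NaBH4 at −78 °C should reduce the aldehyde much faster than the electron-rich, hindered ring B ketone, so the base-sensitive β-alkoxy aldehyde is never warmed or isolated and no stereocentre is touched.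

Step 13
Reactants: 21 (2S,3R,4S)-2-ArA-3-(hydroxymethyl)-4-(ArB-carbonyl)oxolane
Product: 22 target, [(3S,4R,5S)-5-(4-hydroxy-3-methoxyphenyl)-4-(hydroxymethyl)oxolan-3-yl](4-hydroxy-3,5-dimethoxyphenyl)methanone
Conditions: TBAF, AcOH, THF, 0 °C
Reagents that add atoms: none
Why: Fluoride cleavage of both aryl Si–O bonds, buffered with acetic acid so that no free phenoxide can open the β-alkoxy ketone or the benzylic ether; the primary alcohol, the ketone and the three stereocentres are untouched.

Compound list (ArA = 3-methoxy-4-(triisopropylsilyloxy)phenyl, ArB = 3,5-dimethoxy-4-(triisopropylsilyloxy)phenyl)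

1 | vanillin (4-hydroxy-3-methoxybenzaldehyde) | COc1cc(C=O)ccc1O | starting material
2 | 3-methoxy-4-(triisopropylsilyloxy)benzaldehyde | COc1cc(C=O)ccc1O[Si](C(C)C)(C(C)C)C(C)C | intermediate
3 | rac-1-ArA-prop-2-en-1-ol | COc1cc(C(O)C=C)ccc1O[Si](C(C)C)(C(C)C)C(C)C | intermediate
4 | (S)-1-ArA-prop-2-en-1-ol | COc1cc([C@@H](O)C=C)ccc1O[Si](C(C)C)(C(C)C)C(C)C | intermediate
5 | (S)-1-ArA-1-(triethylsilyloxy)prop-2-ene | COc1cc([C@@H](O[Si](CC)(CC)CC)C=C)ccc1O[Si](C(C)C)(C(C)C)C(C)C | intermediate
6 | secondary ozonide of 5, 3-[(R)-ArA(triethylsilyloxy)methyl]-1,2,4-trioxolane, ring carbon as a mixture | COc1cc([C@@H](O[Si](CC)(CC)CC)C2OOCO2)ccc1O[Si](C(C)C)(C(C)C)C(C)C | intermediate (not isolated)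
7 | (R)-2-ArA-2-(triethylsilyloxy)acetaldehyde | COc1cc([C@@H](O[Si](CC)(CC)CC)C=O)ccc1O[Si](C(C)C)(C(C)C)C(C)C | intermediate
8 | nitromethane | C[N+](=O)[O-] | starting material
9 | (1R,2RS)-1-ArA-3-nitro-1-(triethylsilyloxy)propan-2-ol (nitroaldol) | COc1cc([C@@H](O[Si](CC)(CC)CC)C(O)C[N+](=O)[O-])ccc1O[Si](C(C)C)(C(C)C)C(C)C | intermediate (not isolated)
10 | (1R,2RS)-1-ArA-3-nitro-1-(triethylsilyloxy)propan-2-yl methanesulfonate | COc1cc([C@@H](O[Si](CC)(CC)CC)C(OS(C)(=O)=O)C[N+](=O)[O-])ccc1O[Si](C(C)C)(C(C)C)C(C)C | intermediate (not isolated)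
11 | (S,E)-1-ArA-3-nitro-1-(triethylsilyloxy)prop-2-ene | COc1cc([C@@H](O[Si](CC)(CC)CC)/C=C/[N+](=O)[O-])ccc1O[Si](C(C)C)(C(C)C)C(C)C | intermediate
12 | (S,E)-1-ArA-3-nitroprop-2-en-1-ol | COc1cc([C@@H](O)/C=C/[N+](=O)[O-])ccc1O[Si](C(C)C)(C(C)C)C(C)C | intermediate
13 | syringaldehyde (4-hydroxy-3,5-dimethoxybenzaldehyde) | COc1cc(C=O)cc(OC)c1O | starting material
14 | 3,5-dimethoxy-4-(triisopropylsilyloxy)benzaldehyde | COc1cc(C=O)cc(OC)c1O[Si](C(C)C)(C(C)C)C(C)C | intermediate
15 | rac-1-ArB-prop-2-en-1-ol | COc1cc(C(O)C=C)cc(OC)c1O[Si](C(C)C)(C(C)C)C(C)C | intermediate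
16 | 1-ArB-prop-2-en-1-one | C=CC(=O)c1cc(OC)c(O[Si](C(C)C)(C(C)C)C(C)C)c(OC)c1 | intermediate
17 | (S,E)-1-ArB-3-[(1-ArA-3-nitroprop-2-en-1-yl)oxy]propan-1-one (oxa-Michael adduct) | COc1cc([C@@H](OCCC(=O)c2cc(OC)c(O[Si](C(C)C)(C(C)C)C(C)C)c(OC)c2)/C=C/[N+](=O)[O-])ccc1O[Si](C(C)C)(C(C)C)C(C)C | intermediate (not isolated)
18 | (2S,3R,4S)-2-ArA-3-(nitromethyl)-4-(ArB-carbonyl)oxolane, all-trans | COc1cc([C@H]2OC[C@@H](C(=O)c3cc(OC)c(O[Si](C(C)C)(C(C)C)C(C)C)c(OC)c3)[C@@H]2C[N+](=O)[O-])ccc1O[Si](C(C)C)(C(C)C)C(C)C | intermediate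
19 | sodium nitronate of 18 (C6 as C=N(O)ONa) | COc1cc([C@H]2OC[C@@H](C(=O)c3cc(OC)c(O[Si](C(C)C)(C(C)C)C(C)C)c(OC)c3)[C@@H]2C=[N+]([O-])[O-])ccc1O[Si](C(C)C)(C(C)C)C(C)C.[Na+] | intermediate (not isolated)
20 | (2S,3S,4S)-2-ArA-4-(ArB-carbonyl)oxolane-3-carbaldehyde | COc1cc([C@H]2OC[C@@H](C(=O)c3cc(OC)c(O[Si](C(C)C)(C(C)C)C(C)C)c(OC)c3)[C@@H]2C=O)ccc1O[Si](C(C)C)(C(C)C)C(C)C | intermediate (not isolated)
21 | (2S,3R,4S)-2-ArA-3-(hydroxymethyl)-4-(ArB-carbonyl)oxolane | COc1cc([C@H]2OC[C@@H](C(=O)c3cc(OC)c(O[Si](C(C)C)(C(C)C)C(C)C)c(OC)c3)[C@@H]2CO)ccc1O[Si](C(C)C)(C(C)C)C(C)C | intermediate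
22 | [(3S,4R,5S)-5-(4-hydroxy-3-methoxyphenyl)-4-(hydroxymethyl)oxolan-3-yl](4-hydroxy-3,5-dimethoxyphenyl)methanone | COc1cc([C@H]2OC[C@@H](C(=O)c3cc(OC)c(O)c(OC)c3)[C@@H]2CO)ccc1O | target

Total step count: 13. Longest linear sequence: 10 steps (steps 1–7, 11, 12, 13, from vanillin); the enone branch is 3 steps (8–10).

Steps most likely to fail

1. Step 11 (Proposed new method). The amine may remove the acidic γ-hydrogen at C2 of 12, which deconjugates the nitroalkene towards a β-nitro ketone and destroys the stereocentre. The alkoxide may also add to a second nitroalkene, the oxa-Michael addition may revert before the ring closes, or 16 may polymerise. The fallback uses known reactions only, sets out from 4 and 16, and returns to the route at 17 and through it at 18; it builds the ether tether before any nitroalkene exists. Alcohol 4 is added to 16 under PMe3 catalysis (phosphine-catalysed oxa-Michael addition, THF, rt) to give the ether (S)-1-ArB-3-[(1-ArA-prop-2-en-1-yl)oxy]propan-1-one F1. Ozonolysis (O3, CH2Cl2, −78 °C) gives the secondary ozonide F2, which PPh3 reduces to the α-alkoxy aldehyde F3. Nitromethane 8 with catalytic iPr2NEt gives the nitroaldol F4, and MsCl/iPr2NEt converts it by way of the nitroaldol mesylate F5 into 17. Catalytic DBU in CH2Cl2 at 0 °C then closes 17 to 18 by the intramolecular Michael addition of a ketone to a nitroalkene.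

2. Step 12. The hydride may also reduce the ring B ketone, the β-alkoxy aldehyde may lose O1 by β-elimination or epimerise at C3 if it meets base while warm, and ozone may attack electron-rich ring A. The fallback sets out from 18 and returns at 21; it avoids base, ozone and the aldehyde, and needs no carbonyl differentiation in the reduction. Nitrosative oxidation of the primary nitro group (NaNO2, AcOH, DMSO, 35 °C) gives the carboxylic acid F6. Excess BH3·SMe2 (THF, 0 °C to rt) reduces acid and ketone together to the diol F7, a mixture at C7. MnO2 in CH2Cl2 then re-oxidises only the benzylic carbinol to give 21.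

3. Step 6. Aldehyde 7 may enolise at its α-aryl, α-silyloxy carbon and lose enantiopurity, the TES group may migrate to the new hydroxyl of 9, or the amine may deconjugate 11. The fallback sets out from 5 and returns at 11, bypassing 7 altogether. Radical nitration of the terminal alkene (AgNO2, TEMPO, 4 Å MS, 1,2-dichloroethane, 70 °C) should convert 5 directly into the E-nitroalkene 11 without any enolisable carbonyl intermediate; this fallback makes no new compound (F0).

Further compounds
F1 | step 11 | (S)-1-ArB-3-[(1-ArA-prop-2-en-1-yl)oxy]propan-1-one | COc1cc([C@@H](OCCC(=O)c2cc(OC)c(O[Si](C(C)C)(C(C)C)C(C)C)c(OC)c2)C=C)ccc1O[Si](C(C)C)(C(C)C)C(C)C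
F2 | step 11 | secondary ozonide of F1, 3-[(R)-ArA(3-ArB-3-oxopropoxy)methyl]-1,2,4-trioxolane | COc1cc([C@@H](OCCC(=O)c2cc(OC)c(O[Si](C(C)C)(C(C)C)C(C)C)c(OC)c2)C3OOCO3)ccc1O[Si](C(C)C)(C(C)C)C(C)C
F3 | step 11 | (R)-2-ArA-2-(3-ArB-3-oxopropoxy)acetaldehyde | COc1cc([C@@H](OCCC(=O)c2cc(OC)c(O[Si](C(C)C)(C(C)C)C(C)C)c(OC)c2)C=O)ccc1O[Si](C(C)C)(C(C)C)C(C)C
F4 | step 11 | (3R,2RS)-1-ArB-3-[(1-ArA-2-hydroxy-3-nitropropyl)oxy]propan-1-one (nitroaldol, benzylic centre R, carbinol mixed) | COc1cc([C@@H](OCCC(=O)c2cc(OC)c(O[Si](C(C)C)(C(C)C)C(C)C)c(OC)c2)C(O)C[N+](=O)[O-])ccc1O[Si](C(C)C)(C(C)C)C(C)C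
F5 | step 11 | methanesulfonate of F4 at the secondary hydroxyl | COc1cc([C@@H](OCCC(=O)c2cc(OC)c(O[Si](C(C)C)(C(C)C)C(C)C)c(OC)c2)C(OS(C)(=O)=O)C[N+](=O)[O-])ccc1O[Si](C(C)C)(C(C)C)C(C)C
F6 | step 12 | (2S,3S,4S)-2-ArA-4-(ArB-carbonyl)oxolane-3-carboxylic acid | COc1cc([C@H]2OC[C@@H](C(=O)c3cc(OC)c(O[Si](C(C)C)(C(C)C)C(C)C)c(OC)c3)[C@@H]2C(=O)O)ccc1O[Si](C(C)C)(C(C)C)C(C)C
F7 | step 12 | (2S,3R,4S)-2-ArA-3-(hydroxymethyl)-4-[ArB(hydroxy)methyl]oxolane, carbinol C7 mixed | COc1cc([C@H]2OC[C@@H](C(O)c3cc(OC)c(O[Si](C(C)C)(C(C)C)C(C)C)c(OC)c3)[C@@H]2CO)ccc1O[Si](C(C)C)(C(C)C)C(C)C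
F0 | step 6 | none | none
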